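## Structural features

The target is an open-chain 1,4-diaryl-1,4-diketone. Its backbone is numbered C1 (carbonyl carbon on the 4-methoxyphenyl ring), C2 (methine bearing phenyl), C3 (methine bearing the amide carbonyl C5) and C4 (carbonyl carbon on the 2-hydroxy-4,6-dimethoxyphenyl ring); C5 is joined through nitrogen to a four-carbon chain that ends in a benzamide. The only rings are four separate benzene rings, so the whole difficulty lies in the C1–C4 chain. C2 and C3 are adjacent stereocentres, both R, which places phenyl and the amide carbonyl anti when the chain is drawn extended. C3 sits between two carbonyl groups (C4 and C5) and will epimerise through its enol, whereas C2 is next to one carbonyl (C1) and a phenyl ring and must be made as one enantiomer and then kept away from base. Fragile elements are the β-keto amide (retro-Claisen cleavage), the 1,4-diketone (furan or pyrrole formation with acid or a primary amine), the phenol ortho to C4 (it would close onto a C5 ester to a 4-hydroxycoumarin) and the electron-rich trioxygenated ring. The real problem is site selectivity: the C3–C4 bond has to come from enolate chemistry at C3, but in any open-chain C1 ketone the C2–H, flanked by carbonyl and phenyl, is the more acidic hydrogen. The key step exploits that C1, C2 and C3 can be tied into a three-membered siloxycyclopropane ring in which C1 is a masked ketone, C2 is a ring methine with no carbonyl neighbour, and C3, α to the ester carbonyl C5, carries the only acidic hydrogen; breaking the strained C1–C3 bond afterwards returns the C1 ketone.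

## Logic of the disconnections

14 to 13: the O–CH2 bond of a benzyl ether on the phenol oxygen is cut. The phenol has to stay masked from 6 onwards, because a free ortho-hydroxyl would quench enolate 9, would not pass through the acid chloride 8, and would lactonise onto the C5 ester of 11. The gain is that the last operation is a neutral hydrogenolysis that cannot enolise C2. The forward step must leave both aryl ketones unreduced, and it is the point at which C3 has to settle as R by equilibration.

13 to 11 and 12: the C5–N bond is cut. The two N–H bonds of 12 cannot pass through the strongly basic key step, whereas an ester at C5 is exactly what acidifies C3 in the ring. The cut removes the whole side chain and leaves a β-keto ester. The forward step must make the amine attack C5 and not condense with the C1 or C4 ketone, must not epimerise C2 on heating, and must be run while the phenol is still benzylated.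

11 to 4 and 8 (through 9 and 10): the C3–C4 bond is cut and, in the backward sense, the C1–C3 bond is re-made as a ring bond with silicon on the C1 oxygen. In 11 the C2–H lies between a ketone and a phenyl ring; in 4 the same carbon has no carbonyl neighbour, so only C3 can be deprotonated. The cut divides 11 into two halves of similar size. The forward step demands C-acylation of a hindered enolate by a di-ortho-substituted aroyl chloride, followed by ring opening under non-basic conditions.

4 to 2 and 3: the ring bonds C1–C3 and C2–C3 are cut ([2+1]). The carbene carbon brings in C3 with C5, and one facial choice on a flat alkene fixes C1 and C2 together. The gain is that the one persistent stereocentre, C2, comes from asymmetric catalysis. The forward step demands Z geometry in 2, enantioface control, and 4 as a single C3 diastereomer.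

2 to 1: the O–Si bond is cut, leading to a commercial ketone. The forward step must give the Z enol ether.

8 to 7 to 6 to 5: the C–Cl bond, then one oxidation level at the carboxyl carbon, then the O–benzyl bond are removed. 5 already carries the full substitution pattern of the ring. The forward steps must oxidise without chlorinating the ring and must handle 7 without strong acid.

## Other disconnections considered

Alternative 1: The cut passes through C1–C2 and C3–C4 at once. In the forward direction the flavonol A1 is irradiated above 330 nm with the cinnamamide A2 in the presence of a chiral diol host of the TADDOL type. Excited-state proton transfer turns A1 into an oxidopyrylium, which adds across the alkene of A2 and closes the five-membered carbocycle of the bridged aglain ketone A3. The bridging carbonyl carbon is then excised so that C1 and C4 become ketones and the pyran oxygen becomes the phenol.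
- In favour: both backbone bonds form in one step from two short fragments. The amide side chain is present from the start and the phenol needs no protecting group.
- Against: the host controls the face through hydrogen bonds, and the two amide N–H groups of A2 would compete for them. A ketol shift of A3 to the cyclopenta[b]benzofuran skeleton would divert material. The excision needs at least two oxidative C–C cleavages on an electron-rich arene. A3 has phenyl and amide trans on the ring, which is the C3 epimer of the target, so the same late equilibration is needed.
- Comparison: Alternative 1 is the better plan on convergence and on avoiding a diazo compound and a strong base. It is equal in keeping C2 free of an acidic hydrogen until late. It would be weaker on enantiocontrol at C2, which the chosen plan takes from a metal carbene on a flat enol ether, and on the number of steps after the key step (several, against two).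

Alternative 2: The cut is at C3–C5. In the forward direction the isocyanide A5 would attack C3 of the ene-dione A4 and the C1 carbonyl oxygen would close onto the nitrilium carbon, a formal [4+1] cycloaddition that gives the aminofuran A6 after tautomerisation. A6 would then be hydrolysed with enantioselective protonation to open the ring and create C2.
- In favour: the route is very short. The amide carbon arrives with its side chain, so no ester aminolysis is needed, and no organometallic base is used.
- Against: A6 is achiral, so all stereochemical information must come from protonating a transient enol at C2, in a protic acidic medium where that centre racemises most easily. A6 is a push–pull 2-amino-3-aroylfuran and should resist hydrolysis. The acid needed would also favour furan re-closure of the 1,4-diketone.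
- Comparison: Alternative 2 is clearly better on step count and equal on protecting groups (the benzyl ether is still needed). It is weaker on mechanism, because the chosen plan sets C2 in a C–C bond-forming step of a known catalyst class and keeps it non-acidic until the ketone is unveiled under buffered conditions.

Alternative 3: The cut is the C2–phenyl bond. In the forward direction a rhodium catalyst carrying a chiral bicyclic diene would transfer phenyl from phenylboronic acid A8 to C2 of the triacyl alkene A7 in the presence of aqueous hydroxide base. The product A9 is the same compound as 13.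
- In favour: the key step ends one hydrogenolysis from the target. The enantioselective step is catalytic and late, and the amide is in place beforehand.
- Against: the alkene geometry of A7 is not controlled, and the two isomers may react with opposite facial sense. A7 is a very strong acceptor, open to hydration and to addition at the wrong terminus. The new C2–H is ketone-α and benzylic from the moment it forms, in aqueous base.
- Comparison: Alternative 3 is better on step economy (about five steps against eight). It is equal on protecting groups and on reliance on the final C3 equilibration. It would be weaker on the integrity of C2, which the chosen plan creates inside a ring where it cannot enolise.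

Key step: step 6

Remarks on the chemistry (assumptions):
- The stereodescriptors were checked atom by atom: the Z enol ether 2 leads to phenyl cis to silyloxy in 4, and C2 of 4 is R with the same spatial arrangement as C2 of 14, so no structure needs correcting.
- Design of 4: it is used as one diastereomer (ester trans to silyloxy and phenyl). Copper bisoxazoline catalysts mainly fix the face of the carbene carbon, so the C3 epimer is expected to come from the other face of 2 and would feed S at C2 into step 6.
- The (R,R) enantiomer of the tert-butyl bisoxazoline is assumed to give R at C2, by analogy with the sense known for styrene. If the sense proves opposite, the (S,S) ligand is used with no other change.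
- The (2R,3R) isomer of 14 is assumed to be the more stable, or the crystallising, C3 epimer.

## Route

Step 1
Reactants: 1 1-(4-methoxyphenyl)-2-phenylethanone
Product: 2 (Z)-tert-butyl{[1-(4-methoxyphenyl)-2-phenylethenyl]oxy}dimethylsilane (silyloxy and phenyl on the same side)
Conditions: t-BuMe2SiOTf, Et3N, CH2Cl2, 0 °C to rt
Reagents that add atoms: tert-butyldimethylsilyl trifluoromethanesulfonate, CC(C)(C)[Si](C)(C)OS(=O)(=O)C(F)(F)F
Why: Soft enolisation and O-silylation of an aryl benzyl ketone; the Z isomer, with the two aryl groups trans, is favoured both kinetically and thermodynamically. The tert-butyldimethylsilyl group is chosen because it survives chromatography and the lithium amide of step 6.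

Step 2
Reactants: 2 (Z)-silyl enol ether; 3 methyl diazoacetate
Product: 4 methyl (1S,2S,3R)-2-[(tert-butyldimethylsilyl)oxy]-2-(4-methoxyphenyl)-3-phenylcyclopropane-1-carboxylate (chain C1 S, C2 R, C3 S; phenyl cis to silyloxy; ester trans to both; single diastereomer)
Conditions: 3 (dilute CH2Cl2 solution, slow addition), Cu(MeCN)4PF6 (monovalent copper, 3 mol%), (R,R)-t-Bu-bisoxazoline, CH2Cl2, rt; chromatography to remove the C3 epimer
Reagents that add atoms: none
Why: Copper-carbene [2+1] cyclopropanation of an electron-rich silyl enol ether, a known reaction of copper bisoxazoline catalysts with diazoacetates. The addition is stereospecifically syn, so the Z geometry becomes the cis relation of phenyl and silyloxy, and the ligand 2,2'-(propane-2,2-diyl)bis[(4R)-4-tert-butyl-4,5-dihydrooxazole] selects the alkene face that fixes C1 and C2 together. The ester goes trans to the more crowded side, and the minor epimer is removed because it is expected to carry the opposite C2.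

Step 3
Reactants: 5 2-hydroxy-4,6-dimethoxybenzaldehyde
Product: 6 2-(benzyloxy)-4,6-dimethoxybenzaldehyde
Conditions: BnBr, K2CO3, DMF, 60 °C
Reagents that add atoms: benzyl bromide, BrCc1ccccc1
Why: Williamson ether synthesis on a hydrogen-bonded but acidic ortho-hydroxy aldehyde; warming in DMF overcomes the chelation.

Step 4
Reactants: 6 2-(benzyloxy)-4,6-dimethoxybenzaldehyde
Product: 7 2-(benzyloxy)-4,6-dimethoxybenzoic acid
Conditions: NaClO2, NaH2PO4, 2-methyl-2-butene, t-BuOH/H2O, rt; work-up at pH 3 to 4, cold
Reagents that add atoms: sodium chlorite (NaClO2), [Na+].[O-]Cl=O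
Why: Pinnick oxidation; the alkene scavenger traps HOCl, which would otherwise chlorinate the electron-rich ring. A mild acidic work-up avoids decarboxylation of the trioxygenated benzoic acid.

Step 5
Reactants: 7 2-(benzyloxy)-4,6-dimethoxybenzoic acid
Product: 8 2-(benzyloxy)-4,6-dimethoxybenzoyl chloride
Conditions: (COCl)2, DMF (cat.), CH2Cl2, 0 °C to rt; evaporated and used crude
Reagents that add atoms: oxalyl chloride, O=C(Cl)C(=O)Cl
Why: Vilsmeier-type chlorination of a carboxylic acid; 2,6-dioxygenated aroyl chlorides are shielded and handleable, and the absence of an α-hydrogen rules out ketene formation in step 6.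

Step 6
Reactants: 4 siloxycyclopropane ester; 8 2-(benzyloxy)-4,6-dimethoxybenzoyl chloride
Product: 11 methyl (2R,3R)-2-[2-(benzyloxy)-4,6-dimethoxybenzoyl]-4-(4-methoxyphenyl)-4-oxo-3-phenylbutanoate (chain C2 R; chain C3 drawn R but labile), via lithium ester enolate 9 (not isolated), via C3-aroyl siloxycyclopropane 10 (not isolated)
Conditions: LiN(i-Pr)2 (1.1 equiv), THF, −78 °C; 8, −78 to −30 °C; then Et3N·3HF, 0 °C to rt (same flask)
Reagents that add atoms: none
Why: LiN(i-Pr)2 can remove only the C3–H, the one hydrogen α to a carbonyl group, because C2 is a plain ring methine and C1 bears no hydrogen; the ester enolate 9 then attacks the aroyl chloride 8 by addition–elimination and forms the C3–C4 bond of 10. The closest known reaction type is the deprotonation of methyl 2-siloxycyclopropanecarboxylates with lithium amides, trapping with carbon electrophiles and fluoride-induced opening to γ-oxo esters, combined with Claisen-type C-acylation of lithium ester enolates by acid chlorides. C-acylation is expected over O-acylation because O-acylation would lock an exocyclic double bond onto the three-membered ring whereas C-acylation returns C3 to sp3, and 10 has no α-hydrogen left, so no second equivalent of base is consumed. Et3N·3HF then cleaves the Si–O bond and the C1 oxygen lone pair pushes open the C1–C3 bond, a retro-aldol-type fragmentation driven by ring strain and by the doubly stabilised C3 enolate of the β-keto ester, which is protonated in the buffered medium to give 11. The C1–C3 bond breaks and not the C1–C2 bond, because only C3 can carry the negative charge. No ring is closed. The new stereocentre C3 is not controlled here and need not be, since it lies between two carbonyl groups and is set at the end by equilibration, while C2 takes part in no bond change and keeps the R configuration from step 2. The step needs site selectivity (C3, not C2), which the ring secures, and integrity of C2 once the ketone is unveiled, which the mildly acidic fluoride source secures in place of a basic one.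

Step 7
Reactants: 11 methyl keto ester; 12 N-(4-aminobutyl)benzamide
Product: 13 (2R,3R)-N-(4-benzamidobutyl)-2-[2-(benzyloxy)-4,6-dimethoxybenzoyl]-4-(4-methoxyphenyl)-4-oxo-3-phenylbutanamide (O-benzyl ether of the target; C3 labile)
Conditions: 12 (1.05 equiv), DMAP (0.2 equiv), toluene, 110 °C, 4 Å molecular sieves
Reagents that add atoms: none
Why: Aminolysis of a β-keto ester by a primary amine in hot toluene, a known reaction that runs through the α-oxoketene or DMAP-assisted addition–elimination, with methanol removed by the sieves. The C4 ketone is shielded by its di-ortho-substituted ring against enaminone formation, and the C3–H, the most acidic hydrogen, buffers the amine so that C2 should not be enolised.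

Step 8
Reactants: 13 O-benzyl keto amide
Product: 14 (2R,3R)-N-(4-benzamidobutyl)-2-(2-hydroxy-4,6-dimethoxybenzoyl)-4-(4-methoxyphenyl)-4-oxo-3-phenylbutanamide (target)
Conditions: H2 (1 atm), 10% Pd/C, EtOAc, rt; crystallisation (EtOAc/heptane)
Reagents that add atoms: none
Why: Hydrogenolysis of a benzyl aryl ether; aryl ketones and amides should be inert at 1 atm in a neutral aprotic solvent. C3 equilibrates through the enol of the β-keto amide and the (2R,3R) isomer should be collected on crystallisation, while C2 sees neither acid nor base.

## Compound list

1 | 1-(4-methoxyphenyl)-2-phenylethanone | COc1ccc(C(=O)Cc2ccccc2)cc1 | starting material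
2 | (Z)-tert-butyl{[1-(4-methoxyphenyl)-2-phenylethenyl]oxy}dimethylsilane | COc1ccc(/C(O[Si](C)(C)C(C)(C)C)=C/c2ccccc2)cc1 | intermediate
3 | methyl diazoacetate | COC(=O)C=[N+]=[N-] | starting material
4 | methyl (1S,2S,3R)-2-[(tert-butyldimethylsilyl)oxy]-2-(4-methoxyphenyl)-3-phenylcyclopropane-1-carboxylate | COC(=O)[C@H]1[C@H](c2ccccc2)[C@@]1(O[Si](C)(C)C(C)(C)C)c1ccc(OC)cc1 | intermediate
5 | 2-hydroxy-4,6-dimethoxybenzaldehyde | COc1cc(O)c(C=O)c(OC)c1 | starting material
6 | 2-(benzyloxy)-4,6-dimethoxybenzaldehyde | COc1cc(OCc2ccccc2)c(C=O)c(OC)c1 | intermediate
7 | 2-(benzyloxy)-4,6-dimethoxybenzoic acid | COc1cc(OCc2ccccc2)c(C(=O)O)c(OC)c1 | intermediate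
8 | 2-(benzyloxy)-4,6-dimethoxybenzoyl chloride | O=C(Cl)c1c(OCc2ccccc2)cc(OC)cc1OC | intermediate
9 | lithium ester enolate of 4 (not isolated; enolate geometry not defined) | [Li+].COC([O-])=C1[C@H](c2ccccc2)[C@@]1(O[Si](C)(C)C(C)(C)C)c1ccc(OC)cc1 | intermediate
10 | methyl 1-[2-(benzyloxy)-4,6-dimethoxybenzoyl]-2-[(tert-butyldimethylsilyl)oxy]-2-(4-methoxyphenyl)-3-phenylcyclopropane-1-carboxylate (not isolated; aroyl expected trans to phenyl and silyloxy, either C3 configuration converges) | COC(=O)[C@]1(C(=O)c2c(OCc3ccccc3)cc(OC)cc2OC)[C@H](c2ccccc2)[C@@]1(O[Si](C)(C)C(C)(C)C)c1ccc(OC)cc1 | intermediate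
11 | methyl (2R,3R)-2-[2-(benzyloxy)-4,6-dimethoxybenzoyl]-4-(4-methoxyphenyl)-4-oxo-3-phenylbutanoate | COc1ccc(C(=O)[C@@H](c2ccccc2)[C@@H](C(=O)OC)C(=O)c2c(OCc3ccccc3)cc(OC)cc2OC)cc1 | intermediate
12 | N-(4-aminobutyl)benzamide | NCCCCNC(=O)c1ccccc1 | starting material
13 | (2R,3R)-N-(4-benzamidobutyl)-2-[2-(benzyloxy)-4,6-dimethoxybenzoyl]-4-(4-methoxyphenyl)-4-oxo-3-phenylbutanamide | COc1ccc(C(=O)[C@@H](c2ccccc2)[C@@H](C(=O)NCCCCNC(=O)c2ccccc2)C(=O)c2c(OCc3ccccc3)cc(OC)cc2OC)cc1 | intermediate
14 | (2R,3R)-N-(4-benzamidobutyl)-2-(2-hydroxy-4,6-dimethoxybenzoyl)-4-(4-methoxyphenyl)-4-oxo-3-phenylbutanamide | COc1ccc(C(=O)[C@@H](c2ccccc2)[C@@H](C(=O)NCCCCNC(=O)c2ccccc2)C(=O)c2c(O)cc(OC)cc2OC)cc1 | target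

## Step count and risks

Total: 8 steps. Longest linear sequence: 6 steps (steps 3, 4, 5, 6, 7, 8, from 5 to 14).

Step 6 (key step). The most likely failure is sluggish C-acylation: a quaternary C3 is created next to the quaternary C1, and the acyl carbon of 8 is flanked by two ortho substituents, so the enolate may outlast the addition and decompose or be acylated on oxygen as the mixture is warmed. Fallback (sets out from 4 and 6, returns at 10): enolate 9, generated as in step 6, is added at −78 °C to aldehyde 6, a far less hindered electrophile of a class known to react with these enolates. A cold quench gives methyl 1-{[2-(benzyloxy)-4,6-dimethoxyphenyl](hydroxy)methyl}-2-[(tert-butyldimethylsilyl)oxy]-2-(4-methoxyphenyl)-3-phenylcyclopropane-1-carboxylate F1 (either carbinol configuration). Oxidation with Dess–Martin periodinane (NaHCO3, CH2Cl2) gives 10, which is opened with Et3N·3HF as in step 6. This variant makes 7 and 8 unnecessary.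

Step 2. The trisubstituted, doubly aryl-substituted enol ether may react slowly with the copper carbene, so that carbene dimerisation competes, and discrimination of the alkene faces or of the two ester orientations may be insufficient. Fallback (sets out from 2 and 3, returns at 4): cyclopropanation with Rh2(OAc)4 (divalent rhodium) in CH2Cl2 gives the racemic trans ester, which is resolved by preparative chromatography on a chiral stationary phase. The enantiomer, methyl (1R,2R,3S)-2-[(tert-butyldimethylsilyl)oxy]-2-(4-methoxyphenyl)-3-phenylcyclopropane-1-carboxylate F2, is set aside.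

Step 7. During prolonged heating the primary amine may condense with the C1 ketone and go on to a pyrrole with C4, or the basic medium may slowly enolise C2. Fallback (sets out from 2, returns at 13): the tert-butyl ester series, which reacts through a thermally generated α-oxoketene at lower amine concentration.
- Cyclopropanation of 2 with tert-butyl diazoacetate under the conditions of step 2 gives tert-butyl (1S,2S,3R)-2-[(tert-butyldimethylsilyl)oxy]-2-(4-methoxyphenyl)-3-phenylcyclopropane-1-carboxylate F3.
- Deprotonation gives its lithium enolate F4, and acylation with 8 gives the tert-butyl 1-aroyl cyclopropane ester F5.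
- Et3N·3HF opens F5 to tert-butyl (2R,3R)-2-[2-(benzyloxy)-4,6-dimethoxybenzoyl]-4-(4-methoxyphenyl)-4-oxo-3-phenylbutanoate F6.
- F6 is heated in toluene at 100 to 110 °C while 12 is added slowly. Loss of tert-butanol gives the α-oxoketene (3S)-2-[2-(benzyloxy)-4,6-dimethoxybenzoyl]-4-(4-methoxyphenyl)-3-phenylbut-1-ene-1,4-dione F7, which the amine traps at once to give 13.

Step 8. The position or the rate of the C3 equilibrium may leave a mixture of epimers, and slow over-reduction of the aryl ketones may set in if the hydrogenolysis is prolonged to force conversion. Fallback (sets out from 13, returns at 14): the hydrogenolysis is stopped at full debenzylation and the epimers are separated by chromatography. The unwanted (2S,3R)-N-(4-benzamidobutyl)-2-(2-hydroxy-4,6-dimethoxybenzoyl)-4-(4-methoxyphenyl)-4-oxo-3-phenylbutanamide F8 is re-equilibrated at room temperature with a trace of Et3N in CH2Cl2 and returned to the separation, so that the material converges on 14 by recycling and not by crystallisation alone.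

## Further compounds

F1 | step 6 | methyl 1-{[2-(benzyloxy)-4,6-dimethoxyphenyl](hydroxy)methyl}-2-[(tert-butyldimethylsilyl)oxy]-2-(4-methoxyphenyl)-3-phenylcyclopropane-1-carboxylate | COC(=O)[C@]1(C(O)c2c(OCc3ccccc3)cc(OC)cc2OC)[C@H](c2ccccc2)[C@@]1(O[Si](C)(C)C(C)(C)C)c1ccc(OC)cc1
F2 | step 2 | methyl (1R,2R,3S)-2-[(tert-butyldimethylsilyl)oxy]-2-(4-methoxyphenyl)-3-phenylcyclopropane-1-carboxylate | COC(=O)[C@@H]1[C@@H](c2ccccc2)[C@]1(O[Si](C)(C)C(C)(C)C)c1ccc(OC)cc1
F3 | step 7 | tert-butyl (1S,2S,3R)-2-[(tert-butyldimethylsilyl)oxy]-2-(4-methoxyphenyl)-3-phenylcyclopropane-1-carboxylate | CC(C)(C)OC(=O)[C@H]1[C@H](c2ccccc2)[C@@]1(O[Si](C)(C)C(C)(C)C)c1ccc(OC)cc1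
F4 | step 7 | lithium enolate of F3 | [Li+].CC(C)(C)OC([O-])=C1[C@H](c2ccccc2)[C@@]1(O[Si](C)(C)C(C)(C)C)c1ccc(OC)cc1
F5 | step 7 | tert-butyl 1-[2-(benzyloxy)-4,6-dimethoxybenzoyl]-2-[(tert-butyldimethylsilyl)oxy]-2-(4-methoxyphenyl)-3-phenylcyclopropane-1-carboxylate | CC(C)(C)OC(=O)[C@]1(C(=O)c2c(OCc3ccccc3)cc(OC)cc2OC)[C@H](c2ccccc2)[C@@]1(O[Si](C)(C)C(C)(C)C)c1ccc(OC)cc1
F6 | step 7 | tert-butyl (2R,3R)-2-[2-(benzyloxy)-4,6-dimethoxybenzoyl]-4-(4-methoxyphenyl)-4-oxo-3-phenylbutanoate | COc1ccc(C(=O)[C@@H](c2ccccc2)[C@@H](C(=O)OC(C)(C)C)C(=O)c2c(OCc3ccccc3)cc(OC)cc2OC)cc1
F7 | step 7 | (3S)-2-[2-(benzyloxy)-4,6-dimethoxybenzoyl]-4-(4-methoxyphenyl)-3-phenylbut-1-ene-1,4-dione | COc1ccc(C(=O)[C@@H](c2ccccc2)C(=C=O)C(=O)c2c(OCc3ccccc3)cc(OC)cc2OC)cc1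
F8 | step 8 | (2S,3R)-N-(4-benzamidobutyl)-2-(2-hydroxy-4,6-dimethoxybenzoyl)-4-(4-methoxyphenyl)-4-oxo-3-phenylbutanamide | COc1ccc(C(=O)[C@@H](c2ccccc2)[C@H](C(=O)NCCCCNC(=O)c2ccccc2)C(=O)c2c(O)cc(OC)cc2OC)cc1
A1 | alternative 1 | 3-hydroxy-5,7-dimethoxy-2-(4-methoxyphenyl)-4H-chromen-4-one | COc1ccc(-c2oc3cc(OC)cc(OC)c3c(=O)c2O)cc1
A2 | alternative 1 | (E)-N-(4-benzamidobutyl)-3-phenylprop-2-enamide | O=C(/C=C/c1ccccc1)NCCCCNC(=O)c1ccccc1
A3 | alternative 1 | bridged aglain ketone | O=C1[C@]2(c3ccc(OC)cc3)Oc3cc(OC)cc(OC)c3[C@@]1(O)[C@@H](C(=O)NCCCCNC(=O)c1ccccc1)[C@@H]2c1ccccc1
A4 | alternative 2 | (E)-4-[2-(benzyloxy)-4,6-dimethoxyphenyl]-1-(4-methoxyphenyl)-2-phenylbut-2-ene-1,4-dione | COc1ccc(C(=O)/C(c2ccccc2)=C/C(=O)c2c(OCc3ccccc3)cc(OC)cc2OC)cc1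
A5 | alternative 2 | N-(4-isocyanobutyl)benzamide | [C-]#[N+]CCCCNC(=O)c1ccccc1
A6 | alternative 2 | N-[4-({3-[2-(benzyloxy)-4,6-dimethoxybenzoyl]-5-(4-methoxyphenyl)-4-phenylfuran-2-yl}amino)butyl]benzamide | COc1ccc(-c2oc(NCCCCNC(=O)c3ccccc3)c(C(=O)c3c(OCc4ccccc4)cc(OC)cc3OC)c2-c2ccccc2)cc1
A7 | alternative 3 | (E)-N-(4-benzamidobutyl)-2-[2-(benzyloxy)-4,6-dimethoxybenzoyl]-4-(4-methoxyphenyl)-4-oxobut-2-enamide (geometry not controlled) | COc1ccc(C(=O)/C=C(/C(=O)NCCCCNC(=O)c2ccccc2)C(=O)c2c(OCc3ccccc3)cc(OC)cc2OC)cc1
A8 | alternative 3 | phenylboronic acid | OB(O)c1ccccc1
A9 | alternative 3 | O-benzyl ether of the target (identical with 13) | COc1ccc(C(=O)[C@@H](c2ccccc2)[C@@H](C(=O)NCCCCNC(=O)c2ccccc2)C(=O)c2c(OCc3ccccc3)cc(OC)cc2OC)cc1
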